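Numbering used in the discussion: the ring carbons of the target are C1 (imidazolyl), C2 (CH2N), C3 (CH2N) and C4 (imidazolyl). Systematic names of intermediates use their own locants.

## Analysis of the target

Sceptrin (23) is built on one four-membered carbocycle in which every ring carbon is substituted. C1 and C4 each carry a 2-aminoimidazol-4(5)-yl ring, and C2 and C3 each carry a CH2NH arm acylated by 4-bromopyrrole-2-carboxylic acid. The substituents alternate between the two faces all round the ring (all-trans), and a twofold axis through the midpoints of C1–C4 and C2–C3 makes the molecule C2-symmetric. The four contiguous stereocentres therefore reduce to two independent ones; in the enantiomer required, the imidazole-bearing carbons are S and the aminomethyl-bearing carbons are R. The 2-aminoimidazoles are basic, polar and nucleophilic at several nitrogens, the pyrrole C–Br bonds survive neither organolithium reagents nor hydrogenation, and the pyrrole and amide N–H groups are acidic, so these groups must arrive late and in a fixed order. The difficulty is to make a strained, fully substituted cyclobutane in head-to-head, all-trans form as one enantiomer while carrying two heteroaromatic rings that bind metals and acids. The feature exploited is that the atom sequence imidazole–C1–C2–CH2N, and by symmetry imidazole–C4–C3–CH2N, is the carbon skeleton of urocanic acid (1): heteroaryl carbon, β-carbon, α-carbon, carboxyl carbon. The ring is thus formally two urocanate units joined β to β (C1–C4) and α to α (C2–C3), and at the ester oxidation level only C2 and C3 are acidic, so the two bonds and the two kinds of stereocentre can be made in separate events.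

## Retrosynthetic reasoning

The last bonds cut are the two N–trityl bonds and the two amide C–N bonds: 23 comes from its bis-trityl derivative 22, and 22 from tetra-amine 20 and acyl donor 21. The bromopyrroles are attached this late because they tolerate neither the organolithium step nor the hydrogenation that precede them. The forward acylation must pick the two primary alkylamines of 20 out of four amino groups; the trityl groups flanking the 2-amino groups help here.

All four nitrogen atoms of 20 are traced back to azide in 19. The two exocyclic C–N bonds are cut to C–O bonds (19 from dimesylate 18 and diol 17). The two imidazole C2–N bonds are cut to C2–H bonds (16 from 14), because C2 of an N-protected imidazole is its most acidic carbon and can be metalated and aminated with an electrophilic azide source. Compatibility fixes the order: the C2–N bonds are made while the oxygens are still silyl-protected (14, 16), since alkyl azides and sulfonates would not survive the metalation.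

The two CH2O carbons are carboxyl carbons in reduced form, so diol 13 comes from diester 12. The skeleton is unchanged, but C2 and C3 now carry acidifying groups, which makes the ring-closing bond accessible and the configuration at these centres correctable.

In 12 the C2–C3 bond, between the two ester-bearing carbons, is cut. It is the only ring bond flanked by two carbonyl groups, so in the forward sense it can be made by oxidising the dienolate 11 of open-chain diester 10. Cutting here, and not at C1–C2 or C3–C4, keeps the precursor C2-symmetric and leaves the non-epimerisable imidazole-bearing centres already fixed. The forward reaction must close a four-membered ring from an adipate, place both esters trans to their imidazole neighbours, and avoid the five-membered Claisen-type closure open to a half-enolised diester.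

Diester 10 is cut at its central bond, C1–C4 of the target, into two identical three-carbon units. This bond links the β-carbons of two urocanate units, so forward it is a reductive β,β-coupling (hydrodimerisation) of an electron-poor alkene. It must give the chiral, non-meso diastereomer as one enantiomer. For that reason the acceptor is oxazolidinone imide 8 and the coupling product is bis-imide 9, from which the esters of 10 are released with recovery of auxiliary 6.

Imide 8 is cut at the N-acyl bond into acid 5 and oxazolidinone 6, and 5 goes back through esters 4 and 2 to urocanic acid (1) and trityl chloride (3). The trityl group goes selectively to the ring nitrogen remote from the side chain, withstands bases, hydrides, one-electron reductants and organolithiums, leaves C2 open for the later metalation, and is removed by acid at the very end.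

## Alternatives that were turned down

Alternative 1: Both imidazole rings would be disconnected instead of the carbocycle (in each, the C4–C5 bond and the N1–C2 bond), leading back to the all-trans cyclobutane dialdehyde A1. Forward, A1 would be converted into its bis-aldimine with an electron-rich benzylamine and treated with a tosylmethyl isocyanide and carbonate base, a twofold van Leusen annulation giving A2.
- For: the annulation is a dependable, two-directional ring synthesis, and no metal-binding heterocycle is present while the carbocycle is made. The aminomethyl nitrogens are already in place, so no displacement has to be run next to a nucleophilic imidazole; on this point it is stronger than the chosen route.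
- Against: it does not make the cyclobutane. A1, with its four stereocentres, would need a separate multi-step enantioselective ring synthesis. The 1,5-substitution pattern puts the N-benzyl groups next to the ring, so two of them on adjacent carbons crowd the second annulation. Both imidazoles would still need amination at C2, and six benzyl-type N-substituents must be removed before the bromopyrroles can be attached.
- Comparison: its key step is safer than step 7, but the risk is only moved into the preparation of A1 and the step count is clearly higher. The chosen strategy takes every core carbon and both heterocycles from 1 and reaches the ring in one step from 10.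

Alternative 2: The two ring-to-side-chain bonds at C2 and C3 would be cut, starting from the enantiopure trans-diamide A3, whose ring carbons are C1 and C4 of the target. Forward, a twofold amide-directed, palladium-catalysed C(sp3)–H alkenylation with an (E)-2-arylvinyl iodide and a silver carboxylate would give the bis-styryl compound A4.
- For: the absolute configuration is bought with the starting diacid and not made by an auxiliary-controlled radical coupling; on this point it is stronger than the chosen route. Two C–C bonds form in one operation on a preformed ring. A later de novo imidazole synthesis from a haloketone and a guanidine would bring the 2-amino group in directly and avoid a step like step 10.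
- Against: the directing group delivers each new substituent cis to its amide, so A4 is cis,trans,cis and both amide-bearing carbons must be epimerised to reach the all-trans ring. The second C–H activation takes place on a more crowded ring, and alkenylation of a cyclobutane methylene is less secure than arylation. A long functional-group sequence follows: removal of the directing amides, homologation of each carboxyl carbon into a 2-aminoimidazole, and cleavage of each styryl group to a one-carbon unit that is then aminated.
- Comparison: far more steps follow its key step than follow step 7. The chosen route reaches the all-trans arrangement under thermodynamic control without a planned inversion and has the imidazoles intact from the first step.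

Alternative 3: C1–C2 and C3–C4 would be cut together in a [2+2] sense, the two alkenes being tethered through an amide nitrogen that carries a stereogenic 1-arylethyl group (A5). Forward, triplet-sensitised irradiation of A5 would form C1–C2 in a 5-exo closure and then C3–C4, giving the cis-fused bicyclic lactam A6.
- For: two ring bonds form in one reagent-free photochemical step, which is more direct than making one bond in step 5 and the other in step 7. The tether guarantees head-to-head regiochemistry and the conditions are mild.
- Against: the lactam is cis-fused, so a future imidazole carbon and a future aminomethyl arm on adjacent ring carbons are cis. A tertiary lactam would have to be opened and its α-carbon epimerised. The triplet 1,4-diradical can rotate before closing, which erodes the geometry at C3 and C4. The stereogenic N-substituent lies outside the forming ring, so facial control is weak and diastereomers must be separated. A6 carries differentiated ester and lactam carbonyls although the target is symmetric, and both imidazoles must still be built from carboxyl carbons.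
- Comparison: it is superior in bond economy at the ring-forming step but inferior in stereocontrol and in the length of the endgame. The chosen strategy offers ready-made heterocycles and stereocentres that are either fixed beforehand (C1, C4) or correctable by base (C2, C3).

Key step: step 7

Assumption: the facial sense of the hydrodimerisation is taken from the chelate model (samarium bound to both imide carbonyls, s-cis enoyl, bond formation anti to the benzyl group), which for the (R)-auxiliary gives the (3S,4S)-adipate; if the sense proved opposite, the (S)-auxiliary would be used instead.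

## Route

Step 1
Reactants: 1 urocanic acid
Product: 2 methyl (E)-3-(1H-imidazol-4-yl)acrylate
Conditions: SOCl2 (1.5 equiv), MeOH, 0 °C → reflux; NaHCO3 work-up
Reagents that add atoms: methanol, CO
Why: Acid-mediated (Fischer-type) esterification with HCl generated in situ from SOCl2 and methanol; the imidazole is protonated and inert, and the E-alkene is untouched.

Step 2
Reactants: 2 methyl (E)-3-(1H-imidazol-4-yl)acrylate; 3 trityl chloride
Product: 4 methyl (E)-3-(1-trityl-1H-imidazol-4-yl)acrylate
Conditions: Et3N (1.5 equiv), DMF, rt
Reagents that add atoms: none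
Why: N-Tritylation of the imidazole; the very bulky electrophile is taken up by the ring nitrogen remote from the side chain, which should give the 1,4-disubstituted isomer.

Step 3
Reactants: 4 methyl (E)-3-(1-trityl-1H-imidazol-4-yl)acrylate
Product: 5 (E)-3-(1-trityl-1H-imidazol-4-yl)acrylic acid
Conditions: LiOH·H2O (1.5 equiv), THF/MeOH/H2O, rt; AcOH to pH 5–6, 0 °C
Reagents that add atoms: lithium hydroxide, [Li+].[OH-]
Why: Ester saponification; the N-trityl group is stable to hydroxide, and acidification only to pH 5–6 with acetic acid should leave it in place.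

Step 4
Reactants: 5 (E)-3-(1-trityl-1H-imidazol-4-yl)acrylic acid; 6 (R)-4-benzyl-2-oxazolidinone
Product: 8 (R)-4-benzyl-3-[(E)-3-(1-trityl-1H-imidazol-4-yl)prop-2-enoyl]oxazolidin-2-one, via mixed pivalic anhydride 7 (not isolated)
Conditions: t-BuCOCl (1.1 equiv), Et3N (2.5 equiv), THF, −20 °C; then 6, LiCl (1.2 equiv), −20 °C → rt
Reagents that add atoms: none
Why: N-Acylation of an oxazolidinone through a mixed anhydride with LiCl/Et3N activation; the hindered pivaloyl carbonyl directs attack to the urocanoyl carbonyl, and no stereocentre is formed.

Step 5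
Reactants: 8 (R)-4-benzyl-3-[(E)-3-(1-trityl-1H-imidazol-4-yl)prop-2-enoyl]oxazolidin-2-one (two molecules)
Product: 9 (4R,4'R)-3,3'-[(3S,4S)-3,4-bis(1-trityl-1H-imidazol-4-yl)hexanedioyl]bis(4-benzyloxazolidin-2-one)
Conditions: SmI2 (1.2 equiv per 8), t-BuOH (1.5 equiv per 8), THF, −78 °C
Reagents that add atoms: none
Why: Reductive hydrodimerisation (β,β-coupling) of an N-enoyl oxazolidinone by SmI2: electron transfer gives a samarium-chelated radical anion (both imide carbonyls on samarium, s-cis enoyl), and two such species join at their β-carbons to form the bond that is C1–C4 of the target. Each β-carbon should react on the face away from the benzyl group of its own auxiliary, so both new centres receive the same (S) configuration, which excludes the meso isomer and sets the absolute configuration. t-BuOH protonates the samarium enolates before they can attack an imide carbonyl.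

Step 6
Reactants: 9 (4R,4'R)-3,3'-[(3S,4S)-3,4-bis(1-trityl-1H-imidazol-4-yl)hexanedioyl]bis(4-benzyloxazolidin-2-one)
Product: 10 dimethyl (3S,4S)-3,4-bis(1-trityl-1H-imidazol-4-yl)hexanedioate
Conditions: NaOMe (2.2 equiv), MeOH/CH2Cl2, 0 °C; AcOH quench
Reagents that add atoms: sodium methoxide, C[O-].[Na+]; methanol, CO
Why: Methanolysis of the N-acyl oxazolidinones at the unhindered exocyclic carbonyl; the two stereocentres are β to the carbonyl groups and not acidic, so they should be untouched, and auxiliary 6 is recovered.

Step 7
Reactants: 10 dimethyl (3S,4S)-3,4-bis(1-trityl-1H-imidazol-4-yl)hexanedioate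
Product: 12 dimethyl (1S,2S,3R,4R)-3,4-bis(1-trityl-1H-imidazol-4-yl)cyclobutane-1,2-dicarboxylate (all-trans), via dilithium dienolate 11 (not isolated)
Conditions: LDA [LiN(i-Pr)2] (2.3 equiv), THF, −78 °C (10 added slowly to the base, 0.02 M); anhydrous CuBr2 (2.6 equiv), −78 → 0 °C; crude product: NaOMe (0.2 equiv), MeOH, rt
Reagents that add atoms: none
Why: Intramolecular oxidative coupling of a diester dienolate, the ring-forming counterpart of the oxidative dimerisation of ester enolates to succinates and a known way from adipate dienolates to trans-cyclobutane-1,2-dicarboxylates with divalent copper halides or iodine. CuBr2 takes one electron from one lithium enolate of 11 to give an α-ester radical, which adds to the carbon of the second enolate in a 4-exo-trig closure; the resulting ester ketyl is oxidised by a second CuBr2 to the diester (a bromination followed by 4-exo-tet alkylation would lead to the same bond). The one ring is closed by joining the two former α-carbons (adipate C2 and C5, target C2 and C3), and the short tether together with dilution should favour this closure over intermolecular coupling. Each of the two new stereocentres is controlled by the fixed centre beside it: the (3S,4S) configuration lets the two tritylimidazoles stay anti while the ester arms turn gauche, and each ester then ends up trans to its imidazole neighbour. Because only the two ester-bearing ring carbons are acidic, brief methoxide treatment should move any cis ester into the all-trans arrangement, the thermodynamic minimum, without touching the imidazole-bearing centres. The step needs selective double α-deprotonation of the esters over imidazole C2–H, secured by a small excess of base at −78 °C and by the trityl groups shielding C2, and complete dienolate formation before oxidation, since a mono-enolate could undergo Dieckmann condensation; adding 10 to the base guards against this. The excess of CuBr2 compensates for copper bound at the imidazole N3 atoms.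

Step 8
Reactants: 12 dimethyl (1S,2S,3R,4R)-3,4-bis(1-trityl-1H-imidazol-4-yl)cyclobutane-1,2-dicarboxylate
Product: 13 [(1S,2S,3R,4R)-3,4-bis(1-trityl-1H-imidazol-4-yl)cyclobutane-1,2-diyl]dimethanol
Conditions: LiAlH4 (2.5 equiv), THF, 0 °C → rt; H2O/NaOH work-up
Reagents that add atoms: none
Why: Hydride reduction of both esters to primary alcohols; after this step no ring carbon is epimerisable, so the all-trans configuration is locked.

Step 9
Reactants: 13 [(1S,2S,3R,4R)-3,4-bis(1-trityl-1H-imidazol-4-yl)cyclobutane-1,2-diyl]dimethanol
Product: 14 (1S,2S,3R,4R)-1,2-bis[(tert-butyldimethylsilyloxy)methyl]-3,4-bis(1-trityl-1H-imidazol-4-yl)cyclobutane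
Conditions: TBSCl (2.5 equiv), imidazole (5 equiv), DMF, rt
Reagents that add atoms: tert-butyldimethylsilyl chloride (TBSCl), CC(C)(C)[Si](C)(C)Cl
Why: Silylation of the primary alcohols, so that in the next step the only acidic sites left are the imidazole C2–H bonds.

Step 10
Reactants: 14 (1S,2S,3R,4R)-1,2-bis[(tert-butyldimethylsilyloxy)methyl]-3,4-bis(1-trityl-1H-imidazol-4-yl)cyclobutane
Product: 16 (1S,2S,3R,4R)-3,4-bis(2-azido-1-trityl-1H-imidazol-4-yl)-1,2-bis[(tert-butyldimethylsilyloxy)methyl]cyclobutane, via bis(2-lithioimidazole) 15 (not isolated)
Conditions: n-BuLi (2.5 equiv), THF, −78 → −20 °C; TsN3 (3 equiv), −78 °C → rt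
Reagents that add atoms: tosyl azide (4-methylbenzenesulfonyl azide), Cc1ccc(cc1)S(=O)(=O)N=[N+]=[N-]
Why: Deprotonation of an N-protected imidazole at C2, its most acidic carbon, followed by electrophilic azide transfer: the aryllithium adds to the terminal nitrogen of the sulfonyl azide and the triazenide loses sulfinate. Silyl ethers and trityl groups are inert to n-BuLi at these temperatures.

Step 11
Reactants: 16 (1S,2S,3R,4R)-3,4-bis(2-azido-1-trityl-1H-imidazol-4-yl)-1,2-bis[(tert-butyldimethylsilyloxy)methyl]cyclobutane
Product: 17 [(1S,2S,3R,4R)-3,4-bis(2-azido-1-trityl-1H-imidazol-4-yl)cyclobutane-1,2-diyl]dimethanol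
Conditions: Bu4NF (2.5 equiv), THF, 0 °C → rt
Reagents that add atoms: none
Why: Fluoride-induced cleavage of the silyl ethers; heteroaryl azides and N-trityl groups do not react with fluoride.

Step 12
Reactants: 17 [(1S,2S,3R,4R)-3,4-bis(2-azido-1-trityl-1H-imidazol-4-yl)cyclobutane-1,2-diyl]dimethanol
Product: 18 [(1S,2S,3R,4R)-3,4-bis(2-azido-1-trityl-1H-imidazol-4-yl)cyclobutane-1,2-diyl]bis(methylene) dimethanesulfonate
Conditions: MsCl (2.5 equiv), Et3N (3 equiv), CH2Cl2, 0 °C
Reagents that add atoms: methanesulfonyl chloride, CS(=O)(=O)Cl
Why: Sulfonylation of the two primary alcohols turns them into leaving groups; the product is used without delay.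

Step 13
Reactants: 18 [(1S,2S,3R,4R)-3,4-bis(2-azido-1-trityl-1H-imidazol-4-yl)cyclobutane-1,2-diyl]bis(methylene) dimethanesulfonate
Product: 19 (1R,2R,3S,4S)-1,2-bis(azidomethyl)-3,4-bis(2-azido-1-trityl-1H-imidazol-4-yl)cyclobutane
Conditions: NaN3 (6 equiv), DMF, 60 °C
Reagents that add atoms: sodium azide, [Na+].[N-]=[N+]=[N-]
Why: SN2 displacement of primary mesylates by azide at the exocyclic carbons; no ring stereocentre is involved (the descriptors change only because the substituent priorities change).

Step 14
Reactants: 19 (1R,2R,3S,4S)-1,2-bis(azidomethyl)-3,4-bis(2-azido-1-trityl-1H-imidazol-4-yl)cyclobutane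
Product: 20 (1R,2R,3S,4S)-1,2-bis(aminomethyl)-3,4-bis(2-amino-1-trityl-1H-imidazol-4-yl)cyclobutane
Conditions: H2 (1 atm), 10% Pd/C, MeOH/THF, rt
Reagents that add atoms: none
Why: Catalytic hydrogenation reduces the two alkyl and the two heteroaryl azides to amines with loss of dinitrogen; N-trityl imidazoles tolerate neutral hydrogenation at one atmosphere, and the step precedes the introduction of the C–Br bonds.

Step 15
Reactants: 20 (1R,2R,3S,4S)-1,2-bis(aminomethyl)-3,4-bis(2-amino-1-trityl-1H-imidazol-4-yl)cyclobutane; 21 4-bromo-2-(trichloroacetyl)pyrrole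
Product: 22 N,N'-{[(1R,2R,3S,4S)-3,4-bis(2-amino-1-trityl-1H-imidazol-4-yl)cyclobutane-1,2-diyl]bis(methylene)}bis(4-bromo-1H-pyrrole-2-carboxamide)
Conditions: 21 (2.1 equiv), Na2CO3, DMF, rt
Reagents that add atoms: none
Why: Amide formation by haloform-type acyl transfer from a trichloromethyl ketone with loss of chloroform; this mild acyl donor should react with the primary alkylamines and leave the weakly nucleophilic 2-amino groups, which sit next to the trityl groups, untouched.

Step 16
Reactants: 22 N,N'-{[(1R,2R,3S,4S)-3,4-bis(2-amino-1-trityl-1H-imidazol-4-yl)cyclobutane-1,2-diyl]bis(methylene)}bis(4-bromo-1H-pyrrole-2-carboxamide)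
Product: 23 sceptrin, N,N'-{[(1R,2R,3S,4S)-3,4-bis(2-amino-1H-imidazol-5-yl)cyclobutane-1,2-diyl]bis(methylene)}bis(4-bromo-1H-pyrrole-2-carboxamide)
Conditions: CF3CO2H/CH2Cl2 (1:4), H2O (5 equiv), rt; basic ion-exchange resin to liberate the free base
Reagents that add atoms: none
Why: Acidolysis of the N-trityl groups by an SN1 pathway, the trityl cation being trapped by water; amides and bromopyrroles are stable to the acid, and the product is obtained as its salt before neutralisation.

## Compound list

1 | urocanic acid, (E)-3-(1H-imidazol-4-yl)acrylic acid | OC(=O)/C=C/c1c[nH]cn1 | starting material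
2 | methyl (E)-3-(1H-imidazol-4-yl)acrylate | COC(=O)/C=C/c1c[nH]cn1 | intermediate
3 | trityl chloride | ClC(c1ccccc1)(c1ccccc1)c1ccccc1 | starting material
4 | methyl (E)-3-(1-trityl-1H-imidazol-4-yl)acrylate | COC(=O)/C=C/c1cn(C(c2ccccc2)(c2ccccc2)c2ccccc2)cn1 | intermediate
5 | (E)-3-(1-trityl-1H-imidazol-4-yl)acrylic acid | OC(=O)/C=C/c1cn(C(c2ccccc2)(c2ccccc2)c2ccccc2)cn1 | intermediate
6 | (R)-4-benzyl-2-oxazolidinone | O=C1N[C@H](Cc2ccccc2)CO1 | starting material
7 | (E)-3-(1-trityl-1H-imidazol-4-yl)acrylic pivalic anhydride (not isolated) | CC(C)(C)C(=O)OC(=O)/C=C/c1cn(C(c2ccccc2)(c2ccccc2)c2ccccc2)cn1 | intermediate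
8 | (R)-4-benzyl-3-[(E)-3-(1-trityl-1H-imidazol-4-yl)prop-2-enoyl]oxazolidin-2-one | O=C(/C=C/c1cn(C(c2ccccc2)(c2ccccc2)c2ccccc2)cn1)N1[C@H](Cc2ccccc2)COC1=O | intermediate
9 | (4R,4'R)-3,3'-[(3S,4S)-3,4-bis(1-trityl-1H-imidazol-4-yl)hexanedioyl]bis(4-benzyloxazolidin-2-one) | C(c1ccccc1)(c1ccccc1)(c1ccccc1)n1cnc(c1)[C@H]([C@@H](c1cn(C(c2ccccc2)(c2ccccc2)c2ccccc2)cn1)CC(=O)N1[C@H](Cc2ccccc2)COC1=O)CC(=O)N1[C@H](Cc2ccccc2)COC1=O | intermediate
10 | dimethyl (3S,4S)-3,4-bis(1-trityl-1H-imidazol-4-yl)hexanedioate | C(c1ccccc1)(c1ccccc1)(c1ccccc1)n1cnc(c1)[C@H]([C@@H](c1cn(C(c2ccccc2)(c2ccccc2)c2ccccc2)cn1)CC(=O)OC)CC(=O)OC | intermediate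
11 | dilithium bis(ester enolate) of 10 (not isolated; enolate geometry not specified) | C(c1ccccc1)(c1ccccc1)(c1ccccc1)n1cnc(c1)[C@H]([C@@H](c1cn(C(c2ccccc2)(c2ccccc2)c2ccccc2)cn1)C=C(O[Li])OC)C=C(O[Li])OC | intermediate
12 | dimethyl (1S,2S,3R,4R)-3,4-bis(1-trityl-1H-imidazol-4-yl)cyclobutane-1,2-dicarboxylate (all-trans) | C(c1ccccc1)(c1ccccc1)(c1ccccc1)n1cnc(c1)[C@H]1[C@H](C(=O)OC)[C@@H](C(=O)OC)[C@@H]1c1cn(C(c2ccccc2)(c2ccccc2)c2ccccc2)cn1 | intermediate
13 | [(1S,2S,3R,4R)-3,4-bis(1-trityl-1H-imidazol-4-yl)cyclobutane-1,2-diyl]dimethanol | C(c1ccccc1)(c1ccccc1)(c1ccccc1)n1cnc(c1)[C@H]1[C@H](CO)[C@@H](CO)[C@@H]1c1cn(C(c2ccccc2)(c2ccccc2)c2ccccc2)cn1 | intermediate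
14 | (1S,2S,3R,4R)-1,2-bis[(tert-butyldimethylsilyloxy)methyl]-3,4-bis(1-trityl-1H-imidazol-4-yl)cyclobutane | C(c1ccccc1)(c1ccccc1)(c1ccccc1)n1cnc(c1)[C@H]1[C@H](CO[Si](C)(C)C(C)(C)C)[C@@H](CO[Si](C)(C)C(C)(C)C)[C@@H]1c1cn(C(c2ccccc2)(c2ccccc2)c2ccccc2)cn1 | intermediate
15 | bis(2-lithio) derivative of 14, lithium at C2 of each imidazole (not isolated) | C(c1ccccc1)(c1ccccc1)(c1ccccc1)n1c([Li])nc(c1)[C@H]1[C@H](CO[Si](C)(C)C(C)(C)C)[C@@H](CO[Si](C)(C)C(C)(C)C)[C@@H]1c1cn(C(c2ccccc2)(c2ccccc2)c2ccccc2)c([Li])n1 | intermediate
16 | (1S,2S,3R,4R)-3,4-bis(2-azido-1-trityl-1H-imidazol-4-yl)-1,2-bis[(tert-butyldimethylsilyloxy)methyl]cyclobutane | C(c1ccccc1)(c1ccccc1)(c1ccccc1)n1c(N=[N+]=[N-])nc(c1)[C@H]1[C@H](CO[Si](C)(C)C(C)(C)C)[C@@H](CO[Si](C)(C)C(C)(C)C)[C@@H]1c1cn(C(c2ccccc2)(c2ccccc2)c2ccccc2)c(N=[N+]=[N-])n1 | intermediate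
17 | [(1S,2S,3R,4R)-3,4-bis(2-azido-1-trityl-1H-imidazol-4-yl)cyclobutane-1,2-diyl]dimethanol | C(c1ccccc1)(c1ccccc1)(c1ccccc1)n1c(N=[N+]=[N-])nc(c1)[C@H]1[C@H](CO)[C@@H](CO)[C@@H]1c1cn(C(c2ccccc2)(c2ccccc2)c2ccccc2)c(N=[N+]=[N-])n1 | intermediate
18 | [(1S,2S,3R,4R)-3,4-bis(2-azido-1-trityl-1H-imidazol-4-yl)cyclobutane-1,2-diyl]bis(methylene) dimethanesulfonate | C(c1ccccc1)(c1ccccc1)(c1ccccc1)n1c(N=[N+]=[N-])nc(c1)[C@H]1[C@H](COS(C)(=O)=O)[C@@H](COS(C)(=O)=O)[C@@H]1c1cn(C(c2ccccc2)(c2ccccc2)c2ccccc2)c(N=[N+]=[N-])n1 | intermediate
19 | (1R,2R,3S,4S)-1,2-bis(azidomethyl)-3,4-bis(2-azido-1-trityl-1H-imidazol-4-yl)cyclobutane | C(c1ccccc1)(c1ccccc1)(c1ccccc1)n1c(N=[N+]=[N-])nc(c1)[C@H]1[C@H](CN=[N+]=[N-])[C@@H](CN=[N+]=[N-])[C@@H]1c1cn(C(c2ccccc2)(c2ccccc2)c2ccccc2)c(N=[N+]=[N-])n1 | intermediate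
20 | (1R,2R,3S,4S)-1,2-bis(aminomethyl)-3,4-bis(2-amino-1-trityl-1H-imidazol-4-yl)cyclobutane | C(c1ccccc1)(c1ccccc1)(c1ccccc1)n1c(N)nc(c1)[C@H]1[C@H](CN)[C@@H](CN)[C@@H]1c1cn(C(c2ccccc2)(c2ccccc2)c2ccccc2)c(N)n1 | intermediate
21 | 4-bromo-2-(trichloroacetyl)pyrrole | O=C(c1cc(Br)c[nH]1)C(Cl)(Cl)Cl | starting material
22 | N,N'-{[(1R,2R,3S,4S)-3,4-bis(2-amino-1-trityl-1H-imidazol-4-yl)cyclobutane-1,2-diyl]bis(methylene)}bis(4-bromo-1H-pyrrole-2-carboxamide) | C(c1ccccc1)(c1ccccc1)(c1ccccc1)n1c(N)nc(c1)[C@H]1[C@H](CNC(=O)c2cc(Br)c[nH]2)[C@@H](CNC(=O)c2cc(Br)c[nH]2)[C@@H]1c1cn(C(c2ccccc2)(c2ccccc2)c2ccccc2)c(N)n1 | intermediate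
23 | sceptrin | Nc1ncc([C@H]2[C@H](CNC(=O)c3cc(Br)c[nH]3)[C@@H](CNC(=O)c3cc(Br)c[nH]3)[C@@H]2c2cnc(N)[nH]2)[nH]1 | target

## Step count and risk

Total step count: 16. Longest linear sequence: 16 steps (1 → 23); the route is fully linear, with 3, 6 and 21 entering as purchased reagents.

Least certain steps:

Step 7 (key step). The most likely failures are incomplete double enolisation, which lets a mono-enolate undergo Dieckmann condensation to a five-membered β-keto ester, and intermolecular coupling or simple α-bromination competing with the strained 4-exo closure. Copper may also be held back by coordination to the imidazole N3 atoms. Fallback: a two-electron closure of the same bond. Setting out from 10, the dienolate is trapped with Me3SiCl to give the bis(trimethylsilyl ketene acetal) F1, which is free of base. One equivalent of N-bromosuccinimide at −78 °C converts one ketene acetal into an α-bromo ester, giving the mono-bromo mono-ketene acetal F2. CsF then unmasks the remaining enolate, which displaces bromide in a 4-exo-tet alkylation, and methoxide equilibration of the product brings the route back at 12.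

Step 5. Facial selectivity may be poor or of the opposite sense (the latter is answered by the enantiomeric auxiliary), the meso isomer may form, the alkene may be reduced without coupling, or a samarium enolate may cyclise onto an imide carbonyl. Fallback: give up auxiliary control and resolve. Setting out from 4, the methyl ester is hydrodimerised (SmI2, HMPA, t-BuOH, THF) to the racemic chiral diester, racemic dimethyl (3RS,4RS)-3,4-bis(1-trityl-1H-imidazol-4-yl)hexanedioate F3, from which the meso isomer is removed by crystallisation or chromatography. The enantiomers are separated by preparative chromatography on a polysaccharide-based chiral stationary phase, and the (3S,4S) enantiomer re-enters the route as 10.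

Step 13. A mesylate carbon and an imidazole on the diagonally opposite ring carbon lie on the same face, so intramolecular N-alkylation by the free imidazole N3 to a bridged imidazolium may compete with azide displacement at the β-branched primary carbon. Fallback: introduce the nitrogen at the aldehyde oxidation level so that no carbon electrophile sits next to the imidazoles. Setting out from 17, both alcohols are oxidised with Dess–Martin periodinane (NaHCO3-buffered CH2Cl2) to the all-trans dialdehyde F4; enolisation is harmless because all-trans is the preferred arrangement. Condensation with NH2OH·HCl in pyridine gives the dioxime F5, and LiAlH4 in THF reduces the oximes and both heteroaryl azides together, returning to the route at 20.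

Step 10. The double functionalisation needs both rings to be metalated at C2 and both triazenide adducts to collapse to azide; incomplete azide transfer in one ring or stable triazenes are the likely failures. Fallback: form the C2–N bonds by copper catalysis instead of electrophilic azide transfer. Setting out from 14, the lithiated species is quenched with iodine, a fast and clean trap, to give the bis(2-iodoimidazole) F6. Coupling with NaN3 under CuI/L-proline catalysis (DMSO, 60 °C) returns to the route at 16.

Step 15. Acylation may be incomplete because of the bulky environment, or may spill over onto a 2-amino group or a ring nitrogen. Fallback: change the order of deprotection and acylation. Setting out from 20, the trityl groups are removed first (CF3CO2H, CH2Cl2, H2O) to give the free tetra-amine F7, handled as its salt. Acylation with 21 in DMF with Na2CO3 then relies on the low nucleophilicity of unprotected 2-aminoimidazoles toward a trichloromethyl ketone and leads directly to 23.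

## Further compounds

F1 | step 7 | bis(trimethylsilyl ketene acetal) of 10 (configuration at the two stereocentres as in 10; enol ether geometry not specified) | C(c1ccccc1)(c1ccccc1)(c1ccccc1)n1cnc(c1)[C@H]([C@@H](c1cn(C(c2ccccc2)(c2ccccc2)c2ccccc2)cn1)C=C(O[Si](C)(C)C)OC)C=C(O[Si](C)(C)C)OC
F2 | step 7 | mono-α-bromo ester mono(trimethylsilyl ketene acetal) derived from F1 (mixture at the brominated carbon) | C(c1ccccc1)(c1ccccc1)(c1ccccc1)n1cnc(c1)[C@H]([C@@H](c1cn(C(c2ccccc2)(c2ccccc2)c2ccccc2)cn1)C=C(O[Si](C)(C)C)OC)C(Br)C(=O)OC
F3 | step 5 | racemic dimethyl (3RS,4RS)-3,4-bis(1-trityl-1H-imidazol-4-yl)hexanedioate (both enantiomers) | C(c1ccccc1)(c1ccccc1)(c1ccccc1)n1cnc(c1)[C@H]([C@@H](c1cn(C(c2ccccc2)(c2ccccc2)c2ccccc2)cn1)CC(=O)OC)CC(=O)OC.C(c1ccccc1)(c1ccccc1)(c1ccccc1)n1cnc(c1)[C@@H]([C@H](c1cn(C(c2ccccc2)(c2ccccc2)c2ccccc2)cn1)CC(=O)OC)CC(=O)OC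
F4 | step 13 | all-trans 3,4-bis(2-azido-1-trityl-1H-imidazol-4-yl)cyclobutane-1,2-dicarbaldehyde | C(c1ccccc1)(c1ccccc1)(c1ccccc1)n1c(N=[N+]=[N-])nc(c1)[C@H]1[C@H](C=O)[C@@H](C=O)[C@@H]1c1cn(C(c2ccccc2)(c2ccccc2)c2ccccc2)c(N=[N+]=[N-])n1
F5 | step 13 | dioxime of F4 (oxime geometry not specified) | C(c1ccccc1)(c1ccccc1)(c1ccccc1)n1c(N=[N+]=[N-])nc(c1)[C@H]1[C@H](C=NO)[C@@H](C=NO)[C@@H]1c1cn(C(c2ccccc2)(c2ccccc2)c2ccccc2)c(N=[N+]=[N-])n1
F6 | step 10 | (1S,2S,3R,4R)-1,2-bis[(tert-butyldimethylsilyloxy)methyl]-3,4-bis(2-iodo-1-trityl-1H-imidazol-4-yl)cyclobutane | C(c1ccccc1)(c1ccccc1)(c1ccccc1)n1c(I)nc(c1)[C@H]1[C@H](CO[Si](C)(C)C(C)(C)C)[C@@H](CO[Si](C)(C)C(C)(C)C)[C@@H]1c1cn(C(c2ccccc2)(c2ccccc2)c2ccccc2)c(I)n1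
F7 | step 15 | (1R,2R,3S,4S)-1,2-bis(aminomethyl)-3,4-bis(2-amino-1H-imidazol-5-yl)cyclobutane | Nc1ncc([C@H]2[C@H](CN)[C@@H](CN)[C@@H]2c2cnc(N)[nH]2)[nH]1
A1 | alternative 1 | all-trans 3,4-bis(dibenzylaminomethyl)cyclobutane-1,2-dicarbaldehyde | O=C[C@H]1[C@H](CN(Cc2ccccc2)Cc2ccccc2)[C@@H](CN(Cc2ccccc2)Cc2ccccc2)[C@@H]1C=O
A2 | alternative 1 | all-trans 1,2-bis(dibenzylaminomethyl)-3,4-bis[1-(2,4-dimethoxybenzyl)imidazol-5-yl]cyclobutane | COc1ccc(Cn2cncc2[C@H]2[C@H](CN(Cc3ccccc3)Cc3ccccc3)[C@@H](CN(Cc3ccccc3)Cc3ccccc3)[C@@H]2c2cncn2Cc2ccc(OC)cc2OC)c(OC)c1
A3 | alternative 2 | (1R,2R)-N,N'-di(quinolin-8-yl)cyclobutane-1,2-dicarboxamide | O=C(Nc1cccc2cccnc12)[C@@H]1CC[C@H]1C(=O)Nc1cccc2cccnc12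
A4 | alternative 2 | cis,trans,cis-N,N'-di(quinolin-8-yl)-3,4-di[(E)-styryl]cyclobutane-1,2-dicarboxamide | O=C(Nc1cccc2cccnc12)[C@@H]1[C@H](/C=C/c2ccccc2)[C@@H](/C=C/c2ccccc2)[C@H]1C(=O)Nc1cccc2cccnc12
A5 | alternative 3 | methyl (E)-4-{[(E)-4-(tert-butoxycarbonylamino)but-2-enyl][(S)-1-(4-methoxyphenyl)ethyl]amino}-4-oxobut-2-enoate | COC(=O)/C=C/C(=O)N(C/C=C/CNC(=O)OC(C)(C)C)[C@@H](C)c1ccc(OC)cc1
A6 | alternative 3 | methyl 6-(tert-butoxycarbonylaminomethyl)-3-[(S)-1-(4-methoxyphenyl)ethyl]-2-oxo-3-azabicyclo[3.2.0]heptane-7-carboxylate | O=C1N([C@@H](C)c3ccc(OC)cc3)C[C@@H]2[C@@H](CNC(=O)OC(C)(C)C)[C@H](C(=O)OC)[C@H]12
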